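The plan rests on disconnecting all four bonds of ketal carbon C1 of the 2,9-dioxabicyclo[3.3.1]nona-3,7-diene core. C1 is a masked ketone held between alkene carbon C8, an ethyl group, the dihydropyran oxygen O9 and the enol-ether oxygen O2 of the 4H-1,3-dioxin ring, so it can enter as carbon monoxide. In one flask a palladium-catalysed carbonylative Suzuki–Miyaura coupling joins a Z-alkenyl iodide, CO and an ethylborane, and acid then removes two silyl groups and closes both rings. The precursor is an open-chain C3 ketone with TES-protected C5 and side-chain carbinols and a Z-2-iodoalkene terminus, built by a boron aldol union of two chiral fragments.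

Key step: step 17

Remark: the core locants (C1 ketal carbon, O2, C3=C4, C5, C6, C7=C8, O9) are also used for the open-chain precursors.

Assumption: (+)-Ipc2BOTf (from (−)-α-pinene) is taken to send its Z-enolates to the re face of an aldehyde; if a trial aldol shows the opposite sense, the antipodal triflate is used with no other change.

Step 1
Reactants: 1 (E)-2-methylpent-2-enal
Product: 2 (E)-2-methylpent-2-en-1-ol
Conditions: NaBH4, CeCl3·7H2O, MeOH, 0 °C
Reagents that add atoms: none
Why: Luche 1,2-reduction delivers hydride to the carbonyl only and should leave the trisubstituted E alkene untouched.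

Step 2
Reactants: 2 (E)-2-methylpent-2-en-1-ol
Product: 3 (E)-1-bromo-2-methylpent-2-ene
Conditions: PBr3 (0.4 equiv), Et2O, −10 to 0 °C; used crude
Reagents that add atoms: phosphorus tribromide BrP(Br)Br
Why: Bromide displaces the phosphite ester of the primary allylic alcohol (SN2), and the low temperature should suppress allylic transposition and loss of the E geometry.

Step 3
Reactants: 3 (E)-1-bromo-2-methylpent-2-ene; 4 (S)-4-benzyl-3-propionyloxazolidin-2-one
Product: 5 (S)-4-benzyl-3-[(2R,4E)-2,4-dimethylhept-4-enoyl]oxazolidin-2-one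
Conditions: NaN(SiMe3)2, THF, −78 °C; then 3, −78 to −40 °C
Reagents that add atoms: none
Why: Evans asymmetric alkylation, in which the chelated sodium Z-enolate of 4 is attacked by the reactive allylic bromide on the face opposite the benzyl group, sets the (R) methyl centre next to the CH2 group.

Step 4
Reactants: 5 (S)-4-benzyl-3-[(2R,4E)-2,4-dimethylhept-4-enoyl]oxazolidin-2-one
Product: 6 (2R,4E)-2,4-dimethylhept-4-en-1-ol
Conditions: LiBH4, MeOH (1 equiv), Et2O, 0 °C
Reagents that add atoms: none
Why: Reductive removal of the auxiliary with LiBH4 attacks the exocyclic imide carbonyl selectively and should neither touch the alkene nor epimerise the α-centre.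

Step 5
Reactants: 6 (2R,4E)-2,4-dimethylhept-4-en-1-ol
Product: 7 (2R,4E)-2,4-dimethylhept-4-enal
Conditions: Dess–Martin periodinane, NaHCO3, CH2Cl2, 0 °C to rt; used directly
Reagents that add atoms: none
Why: Buffered Dess–Martin oxidation gives the α-chiral aldehyde under near-neutral conditions that should not epimerise it.

Step 6
Reactants: 7 (2R,4E)-2,4-dimethylhept-4-enal; 8 (R)-4-benzyl-3-propionyloxazolidin-2-one
Product: 9 (R)-4-benzyl-3-[(2R,3S,4R,6E)-3-hydroxy-2,4,6-trimethylnon-6-enoyl]oxazolidin-2-one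
Conditions: 8, Bu2BOTf, iPr2NEt, CH2Cl2, −78 to 0 °C; then 7, −78 to 0 °C; pH 7 buffer, MeOH, H2O2, 0 °C
Reagents that add atoms: none
Why: Evans boron syn-aldol, in which the Z-dibutylboron enolate of 8 reacts through a chair Zimmerman–Traxler transition state under auxiliary control that overrides the modest bias of the α-methyl aldehyde, sets the (2R) methyl centre (the future side-chain methine next to C3) and a (3S) carbinol that is oxidised in the last step.

Step 7
Reactants: 9 (R)-4-benzyl-3-[(2R,3S,4R,6E)-3-hydroxy-2,4,6-trimethylnon-6-enoyl]oxazolidin-2-one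
Product: 10 (2R,3S,4R,6E)-3-hydroxy-N-methoxy-N,2,4,6-tetramethylnon-6-enamide
Conditions: MeONHMe·HCl, AlMe3, CH2Cl2, −20 °C to rt
Reagents that add atoms: N,O-dimethylhydroxylamine hydrochloride CNOC.Cl
Why: Weinreb transamidation by the aluminium amide is assisted by the free β-hydroxyl and should cleave the auxiliary without retro-aldol cleavage or epimerisation.

Step 8
Reactants: 10 (2R,3S,4R,6E)-3-hydroxy-N-methoxy-N,2,4,6-tetramethylnon-6-enamide
Product: 11 (2R,3S,4R,6E)-N-methoxy-N,2,4,6-tetramethyl-3-[(triethylsilyl)oxy]non-6-enamide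
Conditions: TESOTf, 2,6-lutidine, CH2Cl2, −78 to 0 °C
Reagents that add atoms: triethylsilyl trifluoromethanesulfonate CC[Si](CC)(CC)OS(=O)(=O)C(F)(F)F
Why: Silylation with the reactive silyl triflate masks the hindered secondary carbinol for the Grignard, aldol and carbonylation steps.

Step 9
Reactants: 11 (2R,3S,4R,6E)-N-methoxy-N,2,4,6-tetramethyl-3-[(triethylsilyl)oxy]non-6-enamide; 12 ethylmagnesium bromide
Product: 13 (4R,5S,6R,8E)-4,6,8-trimethyl-5-[(triethylsilyl)oxy]undec-8-en-3-one
Conditions: 12 (3 equiv), THF, 0 °C to rt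
Reagents that add atoms: none
Why: Grignard addition to the Weinreb amide stops at the chelated tetrahedral intermediate and should release the ethyl ketone only on work-up.

Step 10
Reactants: 14 methyl (R)-3-hydroxy-2-methylpropanoate (Roche ester)
Product: 15 methyl (R)-3-[(tert-butyldimethylsilyl)oxy]-2-methylpropanoate
Conditions: TBSCl, imidazole, CH2Cl2, rt
Reagents that add atoms: tert-butyldimethylsilyl chloride CC(C)(C)[Si](C)(C)Cl
Why: Standard silylation of the primary alcohol.

Step 11
Reactants: 15 methyl (R)-3-[(tert-butyldimethylsilyl)oxy]-2-methylpropanoate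
Product: 16 (R)-3-[(tert-butyldimethylsilyl)oxy]-2-methylpropanal
Conditions: iBu2AlH (1.1 equiv), CH2Cl2, −78 °C; MeOH, then aq. potassium sodium tartrate
Reagents that add atoms: none
Why: Low-temperature iBu2AlH reduction stops at the aluminium hemiacetal, which should release the aldehyde on work-up with the α-centre intact.

Step 12
Reactants: 16 (R)-3-[(tert-butyldimethylsilyl)oxy]-2-methylpropanal
Product: 17 tert-butyl{[(2S,3Z)-4-iodo-2-methylpent-3-en-1-yl]oxy}dimethylsilane
Conditions: [Ph3PEt]I, n-BuLi, THF, rt; added to iodine, THF, −78 °C; NaN(SiMe3)2, −20 °C; then 16, −78 °C to rt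
Reagents that add atoms: ethyltriphenylphosphonium iodide CC[P+](c1ccccc1)(c1ccccc1)c1ccccc1.[I-]; iodine [I][I]
Why: Stork–Zhao olefination, in which the α-iodo ylide adds to the aldehyde under kinetic control, should give the Z-2-iodoalkene (iodine cis to the chain) and supplies C8, its methyl group and the halide.

Step 13
Reactants: 17 tert-butyl{[(2S,3Z)-4-iodo-2-methylpent-3-en-1-yl]oxy}dimethylsilane
Product: 18 (2S,3Z)-4-iodo-2-methylpent-3-en-1-ol
Conditions: camphorsulfonic acid (cat.), MeOH–CH2Cl2, 0 °C to rt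
Reagents that add atoms: none
Why: Acid-catalysed methanolysis removes the primary TBS ether and should leave the alkenyl iodide untouched.

Step 14
Reactants: 18 (2S,3Z)-4-iodo-2-methylpent-3-en-1-ol
Product: 19 (2S,3Z)-4-iodo-2-methylpent-3-enal
Conditions: Dess–Martin periodinane, NaHCO3, CH2Cl2, 0 °C; crude aldehyde used at once in step 15
Reagents that add atoms: none
Why: Buffered Dess–Martin oxidation should give the β,γ-unsaturated α-chiral aldehyde without conjugation or epimerisation, provided it is not stored.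

Step 15
Reactants: 13 (4R,5S,6R,8E)-4,6,8-trimethyl-5-[(triethylsilyl)oxy]undec-8-en-3-one; 19 (2S,3Z)-4-iodo-2-methylpent-3-enal
Product: 20 (2Z,4S,5S,6R,8R,9S,10R,12E)-5-hydroxy-2-iodo-4,6,8,10,12-pentamethyl-9-[(triethylsilyl)oxy]pentadeca-2,12-dien-7-one
Conditions: 13, (+)-Ipc2BOTf, iPr2NEt, CH2Cl2, −78 °C; then 19, −78 to −20 °C; pH 7 buffer, MeOH, H2O2, 0 °C
Reagents that add atoms: none
Why: Diisopinocampheylboron-mediated syn-aldol, in which kinetic enolisation on the ethyl side gives the Z-enol borinate that adds through a chair Zimmerman–Traxler transition state to the re face of 19 (the anti-Felkin face that Z-enolates favour with α-methyl aldehydes and that the Ipc ligands are chosen to reinforce), should set C5 (5,6-anti) together with a 4,5-syn C4 centre that is erased later, the α-centre of the ketone being expected to exert only a weak bias in a Z-boron enolate.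

Step 16
Reactants: 20 (2Z,4S,5S,6R,8R,9S,10R,12E)-5-hydroxy-2-iodo-4,6,8,10,12-pentamethyl-9-[(triethylsilyl)oxy]pentadeca-2,12-dien-7-one
Product: 21 (2Z,4S,5S,6R,8R,9S,10R,12E)-2-iodo-4,6,8,10,12-pentamethyl-5,9-bis[(triethylsilyl)oxy]pentadeca-2,12-dien-7-one
Conditions: TESOTf, 2,6-lutidine, CH2Cl2, −78 °C
Reagents that add atoms: triethylsilyl trifluoromethanesulfonate CC[Si](CC)(CC)OS(=O)(=O)C(F)(F)F
Why: Low-temperature silylation of the β-hydroxy ketone blocks lactone formation during the carbonylation and retro-aldol cleavage under base.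

Step 17
Reactants: 21 (2Z,4S,5S,6R,8R,9S,10R,12E)-2-iodo-4,6,8,10,12-pentamethyl-5,9-bis[(triethylsilyl)oxy]pentadeca-2,12-dien-7-one; 12 ethylmagnesium bromide; 22 carbon monoxide
Product: 27 (2R,3S,4R,6E)-2-[(1S,5S,6S)-1-ethyl-4,6,8-trimethyl-2,9-dioxabicyclo[3.3.1]nona-3,7-dien-3-yl]-4,6-dimethylnon-6-en-3-ol, via B-ethyl-9-BBN 23 (not isolated), via Z-ethyl enone bis-TES ether 24 (not isolated), via dihydroxy enedione 25 (not isolated), via monocyclic lactol 26 (not isolated)
Conditions: 12, B-methoxy-9-BBN, THF–hexane, −78 °C to rt; then 21, Pd(PPh3)4 (5 mol%), K3PO4, CO (1 atm), THF–1,4-dioxane, rt; CO vented, then HF·pyridine (excess), 0 °C to rt; TsOH·H2O, rt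
Reagents that add atoms: none
Why: Proposed new method: the telescoped carbonylative coupling and bicycloketalisation has not been run as one operation, but each stage follows known reactivity, the closest precedents being the carbonylative Suzuki–Miyaura synthesis of enones from iodoalkenes and 9-alkyl-9-BBN reagents and the acid-driven ketalisation of hydroxy diketones; zerovalent palladium inserts into the C8–I bond with retention, CO inserts to give the acyl-palladium, the ethyl group arrives from base-activated 23 and reductive elimination gives Z-enone 24. HF then frees both hydroxyls (25), the C5 hydroxyl adds to the C1 ketone in a 6-exo-trig closure of the dihydropyran ring (lactol 26), and ionisation to the allylic oxocarbenium ion with capture by the enol oxygen of the C3 ketone (6-endo-trig; alternatively 6-exo-trig addition of the lactol hydroxyl to C3 and loss of water) closes the 4H-1,3-dioxin ring. The only new stereocentre, C1, is dictated by C5 because the one-atom O9 bridge can span C1 and C5 on one face only, and the C4 centre disappears in the enol ether. The step needs retention of the Z C7=C8 geometry, which rests on stereospecific oxidative addition, on the C5 silyl ether that keeps the acyl-palladium from lactonising, and on immediate ring capture of the Z-enone. It also needs dehydration toward C4 and not toward the side-chain methine, which is favoured because only the C3=C4 enol ether lies inside the six-membered dioxin ring of the bridged ketal, the expected thermodynamic sink. The side-chain carbinol is kept at the alcohol oxidation level so that C3 is an isolated ketone and no 1,3-diketone can divert the cascade to a pyranone.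

Step 18
Reactants: 27 (2R,3S,4R,6E)-2-[(1S,5S,6S)-1-ethyl-4,6,8-trimethyl-2,9-dioxabicyclo[3.3.1]nona-3,7-dien-3-yl]-4,6-dimethylnon-6-en-3-ol
Product: 28 (2S,4R,6E)-2-[(1S,5S,6S)-1-ethyl-4,6,8-trimethyl-2,9-dioxabicyclo[3.3.1]nona-3,7-dien-3-yl]-4,6-dimethylnon-6-en-3-one (CNP0232650.2)
Conditions: Dess–Martin periodinane, NaHCO3, CH2Cl2, 0 °C to rt
Reagents that add atoms: none
Why: Bicarbonate-buffered Dess–Martin oxidation of the secondary carbinol should give the ketone without hydrolysing the ketal and enol ether or epimerising the adjacent methine.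

Compound list
1 | (E)-2-methylpent-2-enal | CC/C=C(\C)C=O | starting material
2 | (E)-2-methylpent-2-en-1-ol | CC/C=C(\C)CO | intermediate
3 | (E)-1-bromo-2-methylpent-2-ene | CC/C=C(\C)CBr | intermediate
4 | (S)-4-benzyl-3-propionyloxazolidin-2-one | CCC(=O)N1[C@@H](Cc2ccccc2)COC1=O | starting material
5 | (S)-4-benzyl-3-[(2R,4E)-2,4-dimethylhept-4-enoyl]oxazolidin-2-one | CC/C=C(\C)C[C@@H](C)C(=O)N1[C@@H](Cc2ccccc2)COC1=O | intermediate
6 | (2R,4E)-2,4-dimethylhept-4-en-1-ol | CC/C=C(\C)C[C@@H](C)CO | intermediate
7 | (2R,4E)-2,4-dimethylhept-4-enal | CC/C=C(\C)C[C@@H](C)C=O | intermediate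
8 | (R)-4-benzyl-3-propionyloxazolidin-2-one | CCC(=O)N1[C@H](Cc2ccccc2)COC1=O | starting material
9 | (R)-4-benzyl-3-[(2R,3S,4R,6E)-3-hydroxy-2,4,6-trimethylnon-6-enoyl]oxazolidin-2-one | CC/C=C(\C)C[C@@H](C)[C@H](O)[C@@H](C)C(=O)N1[C@H](Cc2ccccc2)COC1=O | intermediate
10 | (2R,3S,4R,6E)-3-hydroxy-N-methoxy-N,2,4,6-tetramethylnon-6-enamide | CC/C=C(\C)C[C@@H](C)[C@H](O)[C@@H](C)C(=O)N(C)OC | intermediate
11 | (2R,3S,4R,6E)-N-methoxy-N,2,4,6-tetramethyl-3-[(triethylsilyl)oxy]non-6-enamide | CC/C=C(\C)C[C@@H](C)[C@H](O[Si](CC)(CC)CC)[C@@H](C)C(=O)N(C)OC | intermediate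
12 | ethylmagnesium bromide | CC[Mg]Br | starting material
13 | (4R,5S,6R,8E)-4,6,8-trimethyl-5-[(triethylsilyl)oxy]undec-8-en-3-one | CC/C=C(\C)C[C@@H](C)[C@H](O[Si](CC)(CC)CC)[C@@H](C)C(=O)CC | intermediate
14 | methyl (R)-3-hydroxy-2-methylpropanoate | COC(=O)[C@H](C)CO | starting material
15 | methyl (R)-3-[(tert-butyldimethylsilyl)oxy]-2-methylpropanoate | COC(=O)[C@H](C)CO[Si](C)(C)C(C)(C)C | intermediate
16 | (R)-3-[(tert-butyldimethylsilyl)oxy]-2-methylpropanal | O=C[C@H](C)CO[Si](C)(C)C(C)(C)C | intermediate
17 | tert-butyl{[(2S,3Z)-4-iodo-2-methylpent-3-en-1-yl]oxy}dimethylsilane | C/C(I)=C/[C@H](C)CO[Si](C)(C)C(C)(C)C | intermediate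
18 | (2S,3Z)-4-iodo-2-methylpent-3-en-1-ol | C/C(I)=C/[C@H](C)CO | intermediate
19 | (2S,3Z)-4-iodo-2-methylpent-3-enal | C/C(I)=C/[C@H](C)C=O | intermediate
20 | (2Z,4S,5S,6R,8R,9S,10R,12E)-5-hydroxy-2-iodo-4,6,8,10,12-pentamethyl-9-[(triethylsilyl)oxy]pentadeca-2,12-dien-7-one | CC/C=C(\C)C[C@@H](C)[C@H](O[Si](CC)(CC)CC)[C@@H](C)C(=O)[C@H](C)[C@@H](O)[C@@H](C)/C=C(/C)I | intermediate
21 | (2Z,4S,5S,6R,8R,9S,10R,12E)-2-iodo-4,6,8,10,12-pentamethyl-5,9-bis[(triethylsilyl)oxy]pentadeca-2,12-dien-7-one | CC/C=C(\C)C[C@@H](C)[C@H](O[Si](CC)(CC)CC)[C@@H](C)C(=O)[C@H](C)[C@@H](O[Si](CC)(CC)CC)[C@@H](C)/C=C(/C)I | intermediate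
22 | carbon monoxide | [C-]#[O+] | starting material
23 | 9-ethyl-9-borabicyclo[3.3.1]nonane (B-ethyl-9-BBN) | CCB1C2CCCC1CCC2 | intermediate
24 | (4Z,6S,7S,8R,10R,11S,12R,14E)-4,6,8,10,12,14-hexamethyl-7,11-bis[(triethylsilyl)oxy]heptadeca-4,14-diene-3,9-dione | CC/C=C(\C)C[C@@H](C)[C@H](O[Si](CC)(CC)CC)[C@@H](C)C(=O)[C@H](C)[C@@H](O[Si](CC)(CC)CC)[C@@H](C)/C=C(/C)C(=O)CC | intermediate
25 | (4Z,6S,7S,8R,10R,11S,12R,14E)-7,11-dihydroxy-4,6,8,10,12,14-hexamethylheptadeca-4,14-diene-3,9-dione | CC/C=C(\C)C[C@@H](C)[C@H](O)[C@@H](C)C(=O)[C@H](C)[C@@H](O)[C@@H](C)/C=C(/C)C(=O)CC | intermediate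
26 | monocyclic lactol from addition of the C5 hydroxyl of 25 to the C1 ketone: 6-ethyl-6-hydroxy-3,5-dimethyl-3,6-dihydro-2H-pyran carrying the hydroxy keto chain at its C2, drawn as the anomer that closes to 27 | CC/C=C(\C)C[C@@H](C)[C@H](O)[C@@H](C)C(=O)[C@H](C)[C@H]1O[C@@](CC)(O)C(C)=C[C@@H]1C | intermediate
27 | (2R,3S,4R,6E)-2-[(1S,5S,6S)-1-ethyl-4,6,8-trimethyl-2,9-dioxabicyclo[3.3.1]nona-3,7-dien-3-yl]-4,6-dimethylnon-6-en-3-ol | CC/C=C(\C)C[C@@H](C)[C@H](O)[C@@H](C)C1=C(C)[C@H]2O[C@@](CC)(O1)C(C)=C[C@@H]2C | intermediate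
28 | (2S,4R,6E)-2-[(1S,5S,6S)-1-ethyl-4,6,8-trimethyl-2,9-dioxabicyclo[3.3.1]nona-3,7-dien-3-yl]-4,6-dimethylnon-6-en-3-one | CC/C=C(\C)C[C@@H](C)C(=O)[C@@H](C)C1=C(C)[C@H]2O[C@@](CC)(O1)C(C)=C[C@@H]2C | target

Total step count: 18. Longest linear sequence: 13 steps (steps 1 to 9, then 15 to 18, from 1).

Steps most likely to fail

1. Step 17. The ethyl group may be transferred before CO has inserted, the Z-enone may isomerise or the methine next to the C3 ketone may epimerise under base before ring capture, or the cascade may stall at partly desilylated stages in the mixed medium. The fallback uses known chemistry and no CO. It sets out from 21: a Nozaki–Hiyama–Kishi coupling with propanal (CrCl2, NiCl2 cat., DMF–THF, rt), which tolerates the ketone and keeps the alkene geometry, should give the allylic alcohols (both carbinol epimers) F1. Dess–Martin oxidation then gives enone 24, now isolated. HF·pyridine in THF followed by TsOH in CH2Cl2, as a separate operation, takes 24 through 25 and 26 to 27, where the route is rejoined.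

2. Step 15. Facial discrimination may be insufficient in this triply stereodifferentiating aldol if the α-centre of the ketone opposes the aldehyde and the Ipc ligands, and the aldehyde may epimerise or conjugate during a slow addition.

3. Step 12. The hindered iodo ylide may convert the α-branched aldehyde poorly, Z selectivity may erode, and the basic ylide may epimerise the aldehyde. The fallback sets out from 16: Corey–Fuchs olefination (CBr4, PPh3, 2,6-lutidine, CH2Cl2, 0 °C) gives the 1,1-dibromoalkene F2. A trans-selective Negishi monomethylation (Me2Zn, PdCl2(DPEphos), THF, 0 °C) replaces the bromine trans to the chain and gives the Z-2-bromoalkene F3. Bromine–lithium exchange (t-BuLi, Et2O, −78 °C) and an iodine quench, both with retention, give 17, where the route is rejoined.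

Further compounds
F1 | step 17 | allylic alcohols from the chromium-mediated addition of 21 to propanal, both carbinol epimers | CC/C=C(\C)C[C@@H](C)[C@H](O[Si](CC)(CC)CC)[C@@H](C)C(=O)[C@H](C)[C@@H](O[Si](CC)(CC)CC)[C@@H](C)/C=C(/C)C(O)CC
F2 | step 12 | tert-butyl{[(2S)-4,4-dibromo-2-methylbut-3-en-1-yl]oxy}dimethylsilane | BrC(Br)=C[C@H](C)CO[Si](C)(C)C(C)(C)C
F3 | step 12 | tert-butyl{[(2S,3Z)-4-bromo-2-methylpent-3-en-1-yl]oxy}dimethylsilane | C/C(Br)=C/[C@H](C)CO[Si](C)(C)C(C)(C)C
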